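Percent of both substrates charged together is the unit of the readings, so each substrate starts at 50.

- south-west: left-handed substrate 0.27 M; right-handed substrate 0.27 M; reagent 3 equiv; free catalyst 15 mol%; racemization catalyst 0.11 mol%; added ligand 1.1 mM; the very flask that is asked about, followed so far
- flask: left-handed substrate 0.27 M; reagent 3.00 equiv; free catalyst 15 mol%; racemization catalyst 0.11 mol%; added ligand 1.1 mM; right-handed substrate 0.27 M; time 6.0 d

south-west run (percent of the left-handed substrate and right-handed substrate together charged)

| time / h | left-handed product / % | right-handed product / % | left-handed substrate / % |
|---|---|---|---|
| 2.50 | 1.8 | 0.8 | 48.9 |
| 4.00 | 2.1 | 1.1 | 47.5 |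
| 6.00 | 3.1 | 2.1 | 46.6 |
| 10.0 | 5.3 | 2.8 | 44.3 |
| 20.0 | 9.2 | 4.9 | 40.8 |
| 30.0 | 11.9 | 6.2 | 37.2 |

(each reading ± 0.3 percentage points)

1. left-handed product and right-handed product together, in percent of the left-handed substrate and right-handed substrate charged together, at 6.0 d
2. excess of left-handed product over right-handed product in the product at 6.0 d
3. whether the exchange between left-handed substrate and right-handed substrate keeps pace with the reaction: how far the product's excess at 6.0 d gets from its value without exchange to its value with instant exchange (above 80 % keeps pace, below 20 % hardly takes part, else lags behind)

- free catalyst is single-handed; left-handed substrate and right-handed substrate are mirror images of each other, charged as a racemate, each of them at the stated concentration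
- what was read earlier has a scatter of 0.3 percentage points, one standard deviation
- reactions considered so far: 2 free catalyst -> spent catalyst A; racemization catalyst + added ligand <-> idle complex; left-handed substrate + racemization catalyst <-> right-handed substrate + racemization catalyst; reagent + free catalyst + right-handed substrate -> free catalyst + right-handed product; reagent + racemization catalyst -> spent catalyst B; reagent + free catalyst + left-handed substrate -> free catalyst + left-handed product
- an excess is below zero if the other one leads

In the south-west run at 30.0 h, left-handed substrate and left-handed product sum to 49.1 %, so no gain of left-handed material shows, and you may read the right-handed substrate as its start minus the right-handed product.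

Both product-forming steps use the same free catalyst and the same reagent, so at one moment their rates stand as s times left-handed over right-handed substrate, and the decline of the catalyst cancels. Here s is the selectivity factor, the ratio of the two rate constants. Integrated for a flask without exchange, this gives a rule without a clock: the fraction of right-handed substrate left is the s-th root of the fraction of left-handed substrate left. The last reading gives s = 2.23, a reading with its scatter.

So the excess starts at (s−1)/(s+1) = 38.2 %. With instant exchange the substrates stay equal and it stays there. Without exchange the left-handed substrate falls further, the rate ratio drifts down, and the excess must sink below that value.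

The forecast says 40 %, excess 26 %, exchange hardly takes part, on the ground that “Any exchange would push it above 50”. Its selectivity near 2 is lower than my s.

The flask gives 40.1 %, excess 28.9 %, and exchange hardly takes part, at 0.20 % of the way.

    2 free catalyst → spent catalyst A (k = 0.00420 L mol⁻¹ min⁻¹)
    racemization catalyst + added ligand ⇌ idle complex, settled at all times (K = 2.30 × 10⁵ L mol⁻¹)
    left-handed substrate + racemization catalyst ⇌ right-handed substrate + racemization catalyst, rate k3*[racemization catalyst]*[left-handed substrate] forward; the back reaction follows from the equilibrium constant (k = 0.230 L mol⁻¹ min⁻¹)
    reagent + free catalyst + right-handed substrate → free catalyst + right-handed product (k = 0.00300 L² mol⁻² min⁻¹)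
    reagent + racemization catalyst → spent catalyst B (k = 0.00150 L mol⁻¹ min⁻¹)
    reagent + free catalyst + left-handed substrate → free catalyst + left-handed product (k = 0.00650 L² mol⁻² min⁻¹)

In this flask at 6.00 d, 48 % of the left-handed substrate is left, and the rule gives 72.0 % of the right-handed substrate against 71 % found. Without the loss of free catalyst to spent catalyst A, this flask reaches 60.8 % conversion instead of 40.1 % and its excess sinks to 22.8 %: that loss, acting together with the reading at this time and not ten times later, is part of the reason for the conversion and for the excess.

In the neighbour with 5.10 equiv of reagent, 28 % of the left-handed substrate is left, so the rule gives 56.5 % of the right-handed substrate and an excess of 24.7 %; that flask gives 56 % and 23.8 %.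

The data were generated by integration with made-up constants, noise included.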